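Both six-membered rings B (C5–C6–C7–C8–C9–C10 and its primed twin, lindenane numbering) are disconnected at C7–C8 together with the lactone carbonyl C12. This leaves a C2-symmetric cyclobutane-1,2-dione (C8, C8′) whose C9 and C9′ carry finished cyclopropane-fused ring A units with but-2-ynyl arms on C5. One double carbonylative (2+2+1) cycloaddition of ketone, alkyne and CO then closes rings B last, builds both butenolides and sets the two oxygenated quaternary carbons. It exploits C8 being at once a ring B atom, the lactone carbinol carbon and a cyclobutane carbon next to the epimerisable C9. The dione arises from an oxidatively dimerised ester by acyloin ring closure.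

Key step: step 11

Remark: atoms carry the lindenane numbers of the target (cyclopropane C1–C2–C3 with C2 = CH2; ring A = C1, C3, C4, C5, C10; C14 = methyl on C10; C15 = methylene on C4; C11, C12, C13 in the lactone; primes for the second half). Compounds 9 and 11–13 are carried as mixtures of C9/C9′ epimers, which converge at the α-dione 14.

Step 1
Reactants: 1 (S)-2-(but-3-en-1-yl)oxirane
Product: 2 (1S,2S,5R)-bicyclo[3.1.0]hexan-2-ol
Conditions: LiTMP (commercial solution, 1.2 equiv), MTBE, 0 °C to rt; aqueous work-up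
Reagents that add atoms: none
Why: Hodgson cyclopropanation (intramolecular cyclopropanation of an α-lithiated terminal epoxide): the carbenoid carbon adds to the tethered alkene, so the single epoxide stereocentre should fix both ring-fusion carbons (C1 and C3 of the target) and give the trans alcohol.

Step 2
Reactants: 2 (1S,2S,5R)-bicyclo[3.1.0]hexan-2-ol
Product: 3 (1S,5R)-bicyclo[3.1.0]hexan-2-one
Conditions: NaOCl (aq), TEMPO (cat.), KBr (cat.), NaHCO3, CH2Cl2/H2O, 0 °C
Reagents that add atoms: none
Why: TEMPO/hypochlorite (Anelli) oxidation of a secondary alcohol; the cyclopropane and the ring-fusion centres are not touched.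

Step 3
Reactants: 3 (1S,5R)-bicyclo[3.1.0]hexan-2-one
Product: 4 (1S,5S)-bicyclo[3.1.0]hex-3-en-2-one
Conditions: IBX, 4-methoxypyridine N-oxide, DMSO, 40 °C
Reagents that add atoms: none
Why: IBX-mediated α,β-dehydrogenation of a ketone; enolisation is possible only towards the CH2 side because the other α-carbon is a cyclopropane bridgehead.

Step 4
Reactants: 4 (1S,5S)-bicyclo[3.1.0]hex-3-en-2-one
Product: 6 (1S,5R)-4-methylbicyclo[3.1.0]hex-3-en-2-one, via trimethylsilyl enol ether 5 (not isolated)
Conditions: MeMgBr, CuBr·SMe2 (10 mol %), TMSCl, THF, −78 °C; solvent switch; Pd(OAc)2 (1.05 equiv), MeCN, rt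
Reagents that add atoms: methylmagnesium bromide, C[Mg]Br; chlorotrimethylsilane, C[Si](C)(C)Cl (its silyl group stays only in 5)
Why: Copper-catalysed conjugate addition with silyl trapping, then Saegusa–Ito oxidation of 5, returns the enone with the methyl group on the β-carbon (C10); the transient stereocentre at C10 is erased.

Step 5
Reactants: 6 (1S,5R)-4-methylbicyclo[3.1.0]hex-3-en-2-one; 7 tert-butyl[(1-methoxyethenyl)oxy]dimethylsilane
Product: 8 methyl 2-[4-(tert-butyldimethylsilyloxy)-2-methylbicyclo[3.1.0]hex-3-en-2-yl]acetate (C10 quaternary: methyl syn, acetate arm anti to the cyclopropane CH2)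
Conditions: Tf2NH (2 mol %, gives the silyl triflimide catalyst from 7), CH2Cl2, −78 °C; 6 added last
Reagents that add atoms: none
Why: Mukaiyama–Michael addition with silyl transfer: the ketene silyl acetal should attack the β,β-disubstituted enone at C10 on the face opposite the cyclopropane CH2, which sets the quaternary C10 with its methyl syn to the cyclopropane, and the ketone stays masked as the silyl enol ether.

Step 6
Reactants: 8 methyl 2-[4-(tert-butyldimethylsilyloxy)-2-methylbicyclo[3.1.0]hex-3-en-2-yl]acetate (2 equiv)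
Product: 9 dimethyl 2,3-bis[4-(tert-butyldimethylsilyloxy)-2-methylbicyclo[3.1.0]hex-3-en-2-yl]butanedioate (C9/C9′ epimer mixture)
Conditions: LDA (commercial solution, 1.05 equiv), THF, −78 °C; then Cu(O2CCH(C2H5)C4H9)2 (copper bis(2-ethylhexanoate), 1.1 equiv), −78 °C to rt
Reagents that add atoms: none
Why: Oxidative homocoupling of a lithium ester enolate by one-electron oxidation with a divalent copper carboxylate forms the C9–C9′ bond; the silyl enol ethers are inert to LDA, and C9/C9′ need no control here because they are equilibrated at the stage of 14.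

Step 7
Reactants: 9 dimethyl 2,3-bis[4-(tert-butyldimethylsilyloxy)-2-methylbicyclo[3.1.0]hex-3-en-2-yl]butanedioate; 10 1-bromobut-2-yne (2.4 equiv)
Product: 11 dimethyl 2,3-bis[3-(but-2-yn-1-yl)-2-methyl-4-oxobicyclo[3.1.0]hexan-2-yl]butanedioate (butynyl on C5 cis to the C14 methyl)
Conditions: BnMe3NF (dried, 2.2 equiv), 4 Å molecular sieves, THF, −78 to 0 °C
Reagents that add atoms: none
Why: Fluoride-promoted regiospecific alkylation of silyl enol ethers through ammonium enolates (SN2 at the propargylic bromide): the electrophile should enter C5 anti to the bulky succinate-bearing substituent of the neighbouring quaternary C10, that is cis to the C14 methyl, which gives H-5 trans to C14 as in the target.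

Step 8
Reactants: 11 dimethyl 2,3-bis[3-(but-2-yn-1-yl)-2-methyl-4-oxobicyclo[3.1.0]hexan-2-yl]butanedioate
Product: 12 dimethyl 2,3-bis[3-(but-2-yn-1-yl)-2-methyl-4-methylidenebicyclo[3.1.0]hexan-2-yl]butanedioate
Conditions: Zn, CH2Br2, TiCl4 (Lombardo reagent), THF/CH2Cl2, 0 °C to rt
Reagents that add atoms: dibromomethane, BrCBr
Why: Lombardo methylenation, a non-basic zinc–titanium carbenoid olefination, should convert the hindered C4 ketones into the exocyclic methylenes without epimerising C5 and without touching the esters or alkynes.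

Step 9
Reactants: 12 dimethyl 2,3-bis[3-(but-2-yn-1-yl)-2-methyl-4-methylidenebicyclo[3.1.0]hexan-2-yl]butanedioate
Product: 13 3,4-bis[3-(but-2-yn-1-yl)-2-methyl-4-methylidenebicyclo[3.1.0]hexan-2-yl]-1,2-bis(trimethylsilyloxy)cyclobut-1-ene
Conditions: Na (dispersion), TMSCl, toluene, reflux
Reagents that add atoms: chlorotrimethylsilane, C[Si](C)(C)Cl
Why: Acyloin condensation in the Rühlmann variant: four-electron reduction couples the two ester carbonyls to the C8–C8′ bond and closes the cyclobutene, TMSCl traps the enediolate and the methoxide, the bulky 2,3-substituents favour four-membered ring closure, and isolated alkenes and dialkyl alkynes should not be reduced in toluene.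

Step 10
Reactants: 13 3,4-bis[3-(but-2-yn-1-yl)-2-methyl-4-methylidenebicyclo[3.1.0]hexan-2-yl]-1,2-bis(trimethylsilyloxy)cyclobut-1-ene
Product: 14 trans-3,4-bis[3-(but-2-yn-1-yl)-2-methyl-4-methylidenebicyclo[3.1.0]hexan-2-yl]cyclobutane-1,2-dione (C2-symmetric C9/C9′ epimer shown)
Conditions: Br2 (1.0 equiv), CH2Cl2, −78 °C; then iPr2NEt (5 mol %), 0 °C; used without chromatography
Reagents that add atoms: none
Why: Bromination of the electron-rich enediol bis(silyl ether) with loss of two TMSBr gives the 1,2-dione, and at −78 °C with one equivalent the enediol ether should react far faster than the alkenes and alkynes; the amine then equilibrates C9/C9′ (now α to the dione) to the trans isomers, of which 14 is the one consumed in step 11.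

Step 11
Reactants: 14 trans-3,4-bis[3-(but-2-yn-1-yl)-2-methyl-4-methylidenebicyclo[3.1.0]hexan-2-yl]cyclobutane-1,2-dione
Product: 15 target CNP0265879.1 (C2-symmetric cyclobutane-linked bis-lindenanolide)
Conditions: Ru3(CO)12 (10 mol %), P(4-CF3C6H4)3 (30 mol %), iPr2NEt (20 mol %), CO (10 atm), toluene, 150 °C
Reagents that add atoms: carbon monoxide, [C-]#[O+]
Why: Proposed new method: double intramolecular hetero-Pauson–Khand (2+2+1) reaction, in which a zerovalent ruthenium carbonyl fragment bound to the dione and the tethered alkyne undergoes oxidative cyclisation joining C7 to C8 (oxaruthenacyclopentene), CO inserts into the Ru–C11 bond and C–O reductive elimination releases the butenolide, after which the remaining strained α-acyloxy cyclobutanone repeats the sequence. The closest known reactions are the Ru3(CO)12-catalysed cyclocoupling of 1,2-diketones with alkynes and CO to butenolides (intermolecular) and the cyclocarbonylation of alkynyl aldehydes (intramolecular). Ring B closes in the oxidative cyclisation as a six-membered carbocycle through the C7–C8 bond onto the proximal carbonyl (the distal carbonyl would need a seven-membered ring), and each lactone ring closes by carbonylative C–O bond formation. C8 and C8′ are controlled by the tether through C9–C10, which allows only cis fusion of ring B to the cyclobutane; C9 and C9′, still epimerisable α to the unreacted ketone, should be funnelled through the chair-like closure in which the C9–C9′ bond lies anti to the axial C14 methyl. The step needs the alkynes to react in preference to the 1,1-disubstituted C4 methylenes, which is secured by the two-atom spacing (a four-membered ring would result) and by the chelating dione.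

Compound list
1 | (S)-2-(but-3-en-1-yl)oxirane [(S)-1,2-epoxyhex-5-ene] | C=CCC[C@H]1CO1 | starting material
2 | (1S,2S,5R)-bicyclo[3.1.0]hexan-2-ol | O[C@@H]1[C@H]2C[C@H]2CC1 | intermediate
3 | (1S,5R)-bicyclo[3.1.0]hexan-2-one | O=C1[C@H]2C[C@H]2CC1 | intermediate
4 | (1S,5S)-bicyclo[3.1.0]hex-3-en-2-one | O=C1[C@H]2C[C@H]2C=C1 | intermediate
5 | trimethylsilyl enol ether of 4-methylbicyclo[3.1.0]hexan-2-one (methyl trans to the cyclopropane CH2) | C[Si](C)(C)OC1=C[C@@H](C)[C@@H]2C[C@H]12 | intermediate
6 | (1S,5R)-4-methylbicyclo[3.1.0]hex-3-en-2-one | O=C1[C@H]2C[C@H]2C(C)=C1 | intermediate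
7 | tert-butyl[(1-methoxyethenyl)oxy]dimethylsilane | C=C(OC)O[Si](C)(C)C(C)(C)C | starting material
8 | methyl 2-[4-(tert-butyldimethylsilyloxy)-2-methylbicyclo[3.1.0]hex-3-en-2-yl]acetate (methyl syn to the cyclopropane CH2) | COC(=O)C[C@@]1(C)[C@@H]2C[C@@H]2C(O[Si](C)(C)C(C)(C)C)=C1 | intermediate
9 | dimethyl 2,3-bis[4-(tert-butyldimethylsilyloxy)-2-methylbicyclo[3.1.0]hex-3-en-2-yl]butanedioate (C9/C9′ mixture) | COC(=O)C([C@@]1(C)[C@@H]2C[C@@H]2C(O[Si](C)(C)C(C)(C)C)=C1)C([C@@]1(C)[C@@H]2C[C@@H]2C(O[Si](C)(C)C(C)(C)C)=C1)C(=O)OC | intermediate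
10 | 1-bromobut-2-yne | CC#CCBr | starting material
11 | dimethyl 2,3-bis[3-(but-2-yn-1-yl)-2-methyl-4-oxobicyclo[3.1.0]hexan-2-yl]butanedioate (C9/C9′ mixture) | COC(=O)C([C@@]1(C)[C@@H]2C[C@@H]2C(=O)[C@@H]1CC#CC)C([C@@]1(C)[C@@H]2C[C@@H]2C(=O)[C@@H]1CC#CC)C(=O)OC | intermediate
12 | dimethyl 2,3-bis[3-(but-2-yn-1-yl)-2-methyl-4-methylidenebicyclo[3.1.0]hexan-2-yl]butanedioate (C9/C9′ mixture) | COC(=O)C([C@@]1(C)[C@@H]2C[C@@H]2C(=C)[C@@H]1CC#CC)C([C@@]1(C)[C@@H]2C[C@@H]2C(=C)[C@@H]1CC#CC)C(=O)OC | intermediate
13 | 3,4-bis[3-(but-2-yn-1-yl)-2-methyl-4-methylidenebicyclo[3.1.0]hexan-2-yl]-1,2-bis(trimethylsilyloxy)cyclobut-1-ene (C9/C9′ mixture) | C[Si](C)(C)OC1=C(O[Si](C)(C)C)C([C@@]2(C)[C@@H]3C[C@@H]3C(=C)[C@@H]2CC#CC)C1[C@@]1(C)[C@@H]2C[C@@H]2C(=C)[C@@H]1CC#CC | intermediate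
14 | trans-3,4-bis[3-(but-2-yn-1-yl)-2-methyl-4-methylidenebicyclo[3.1.0]hexan-2-yl]cyclobutane-1,2-dione | O=C1C(=O)[C@H]([C@@]2(C)[C@@H]3C[C@@H]3C(=C)[C@@H]2CC#CC)[C@H]1[C@@]1(C)[C@@H]2C[C@@H]2C(=C)[C@@H]1CC#CC | intermediate
15 | CNP0265879.1, C2-symmetric cyclobutane-linked bis-lindenanolide | C=C1[C@H]2C[C@H]2[C@@]2(C)[C@H]1CC1=C(C)C(=O)O[C@]13[C@H]2[C@H]1[C@@]2(C)[C@@H]4C[C@@H]4C(=C)[C@@H]2CC2=C(C)C(=O)O[C@@]213 | target

Total step count: 11. Longest linear sequence: 11 steps (1 to 15).

Steps most likely to fail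

Step 11. The second carbonyl is no longer part of a 1,2-dione after the first annulation and may not enter the oxidative cyclisation. The dione may also be reduced or decarbonylated by the metal, ruthenium hydrides may move the exocyclic C4 double bonds into the ring, and the epimer funnelling at C9 may be too slow. Fallback with known chemistry, setting out from 9: alkylation of the enol ethers with allyl bromide (BnMe3NF, THF) gives the bis(C5-allyl) diketone F1. Lombardo methylenation gives the tetraene diester F2. Acyloin closure (Na, TMSCl, toluene) gives the bis(silyloxy)cyclobutene F3, and Br2 at −78 °C gives the allyl-armed dione F4. Cross-metathesis with methyl 2-(bromomethyl)acrylate (second-generation Hoveyda–Grubbs catalyst, CH2Cl2, 40 °C) gives the bis(2-bromomethyl enoate) F5. Indium metal in DMF then effects a double intramolecular Barbier allylation of the ketones through C7 with spontaneous lactonisation; this closes rings B and the lactones together and gives the bis(α-methylene lactone) F6. Isomerisation of the two conjugated exocyclic double bonds into the lactone rings with RhCl(PPh3)3 and Et3SiH (cat., toluene, 80 °C) comes back to the route at 15.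

Step 9. Sodium may reduce or reductively silylate the alkynes, and ring closure between two carbons flanked by quaternary centres may be slower than intermolecular coupling. Fallback setting out from 12: DIBAL-H (CH2Cl2, −78 °C) gives the 1,4-dialdehyde F7; intramolecular pinacol coupling with SmI2 (THF) gives the cyclobutane-1,2-diol F8; double Swern oxidation comes back to the route at 14.

Step 6. Coupling of two enolates that each sit next to a quaternary carbon may stall at low conversion, give Claisen condensation, or be accompanied by oxidation of the silyl enol ethers. Fallback setting out from 6: commercial dimethyl succinate is converted (LDA, TBSCl) into the bis(ketene silyl acetal) F9, which already contains the C9–C9′ bond; double Mukaiyama–Michael addition of F9 to two equivalents of 6 under the conditions of step 5 comes back to the route at 9.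

Further compounds
F1 | step 11 | dimethyl 2,3-bis[2-methyl-4-oxo-3-(prop-2-en-1-yl)bicyclo[3.1.0]hexan-2-yl]butanedioate | COC(=O)C([C@@]1(C)[C@@H]2C[C@@H]2C(=O)[C@@H]1CC=C)C([C@@]1(C)[C@@H]2C[C@@H]2C(=O)[C@@H]1CC=C)C(=O)OC
F2 | step 11 | dimethyl 2,3-bis[2-methyl-4-methylidene-3-(prop-2-en-1-yl)bicyclo[3.1.0]hexan-2-yl]butanedioate | COC(=O)C([C@@]1(C)[C@@H]2C[C@@H]2C(=C)[C@@H]1CC=C)C([C@@]1(C)[C@@H]2C[C@@H]2C(=C)[C@@H]1CC=C)C(=O)OC
F3 | step 11 | 3,4-bis[2-methyl-4-methylidene-3-(prop-2-en-1-yl)bicyclo[3.1.0]hexan-2-yl]-1,2-bis(trimethylsilyloxy)cyclobut-1-ene | C[Si](C)(C)OC1=C(O[Si](C)(C)C)C([C@@]2(C)[C@@H]3C[C@@H]3C(=C)[C@@H]2CC=C)C1[C@@]1(C)[C@@H]2C[C@@H]2C(=C)[C@@H]1CC=C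
F4 | step 11 | trans-3,4-bis[2-methyl-4-methylidene-3-(prop-2-en-1-yl)bicyclo[3.1.0]hexan-2-yl]cyclobutane-1,2-dione | O=C1C(=O)[C@H]([C@@]2(C)[C@@H]3C[C@@H]3C(=C)[C@@H]2CC=C)[C@H]1[C@@]1(C)[C@@H]2C[C@@H]2C(=C)[C@@H]1CC=C
F5 | step 11 | dione F4 with both allyl termini replaced by C(CH2Br)CO2Me (bis[methyl 2-(bromomethyl)but-2-enoate] arms) | O=C1C(=O)[C@H]([C@@]2(C)[C@@H]3C[C@@H]3C(=C)[C@@H]2CC=C(CBr)C(=O)OC)[C@H]1[C@@]1(C)[C@@H]2C[C@@H]2C(=C)[C@@H]1CC=C(CBr)C(=O)OC
F6 | step 11 | bis(α-methylene lactone) isomer of the target (C7-H, C11=CH2 in both halves) | C=C1[C@H]2C[C@H]2[C@@]2(C)[C@H]1CC1C(=C)C(=O)O[C@]13[C@H]2[C@H]1[C@@]2(C)[C@@H]4C[C@@H]4C(=C)[C@@H]2CC2C(=C)C(=O)O[C@@]213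
F7 | step 9 | 2,3-bis[3-(but-2-yn-1-yl)-2-methyl-4-methylidenebicyclo[3.1.0]hexan-2-yl]butanedial | O=CC([C@@]1(C)[C@@H]2C[C@@H]2C(=C)[C@@H]1CC#CC)C([C@@]1(C)[C@@H]2C[C@@H]2C(=C)[C@@H]1CC#CC)C=O
F8 | step 9 | 3,4-bis[3-(but-2-yn-1-yl)-2-methyl-4-methylidenebicyclo[3.1.0]hexan-2-yl]cyclobutane-1,2-diol | OC1C(O)C([C@@]2(C)[C@@H]3C[C@@H]3C(=C)[C@@H]2CC#CC)C1[C@@]1(C)[C@@H]2C[C@@H]2C(=C)[C@@H]1CC#CC
F9 | step 6 | 1,4-dimethoxy-1,4-bis(tert-butyldimethylsilyloxy)buta-1,3-diene | COC(O[Si](C)(C)C(C)(C)C)=CC=C(OC)O[Si](C)(C)C(C)(C)C
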